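**Plan**
- Retrosynthesis: cut the bond between the methyl-bearing olefinic carbon and the CH2 on the epoxide side, giving a dioxane-bearing 1,1-dibromoalkene and an epoxy-alkylzinc (the vinylic methyl enters at the second C–Br bond). Then cut C6–allyl and O2–C3 of the dioxane, and trim the epoxide side chain back to the epoxy aldehyde of β-cyclogeraniol.
- Enabling feature: that olefinic carbon carries two carbon substituents (CH3, CH2) and is insulated from C6 of the 1,2-dioxane by =CH–CH2–CH2 and from C1 of the 7-oxabicyclo[4.1.0]heptane by CH2–CH2. It can therefore be a CBr2 terminus whose two C–Br bonds differ only in being trans or cis to the dioxane chain.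
- Forward: Evans aldol, diol, mesylate; ozonolysis in MeOH to a hydroperoxy ketal; 6-exo displacement closes the 1,2-dioxane; allylation at C6; chain extension to the aldehyde and gem-dibromoalkene. The epoxy iodide is made separately; a one-pot double Negishi coupling joins the halves; desilylation and oxidation finish.
- Stereochemistry: C2/C3 from the Evans syn-aldol ((R)-auxiliary), with inversion at C3 in the ring closure; C6 from axial allylation cis to the C3 substituent; both epoxide carbons from Sharpless epoxidation with D-(−)-diethyl tartrate; E-olefin from trans-selective first coupling and retentive methylation.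

Key step: step 19

Assumption: allylsilane addition to the six-membered peroxycarbenium ion is taken to follow the axial-attack rule known for six-membered oxocarbenium ions.
Naming: dioxane locants are those of the target throughout (C3 = the CH carrying the branched side chain, C6 = the quaternary carbon).

Step 1
Reactants: 1 4-methylpent-4-en-1-ol
Product: 2 4-methylpent-4-enal
Conditions: TEMPO (10 mol %), PhI(OAc)2, CH2Cl2, rt
Reagents that add atoms: none
Why: Oxoammonium (TEMPO) oxidation stops at the aldehyde and should leave the 1,1-disubstituted alkene untouched.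

Step 2
Reactants: 3 (4R)-4-benzyl-3-propanoyl-1,3-oxazolidin-2-one; 2 4-methylpent-4-enal
Product: 5 (4R)-4-benzyl-3-[(2R,3S)-3-hydroxy-2,6-dimethylhept-6-enoyl]-1,3-oxazolidin-2-one, via Z-boron enolate 4 (not isolated)
Conditions: Bu2BOTf, i-Pr2NEt, CH2Cl2, 0 °C; then 2, −78 → 0 °C; pH 7 buffer, MeOH, H2O2, 0 °C
Reagents that add atoms: none
Why: Evans syn-aldol reaction, in which the Z-boron enolate reacts through a closed Zimmerman–Traxler transition state whose one face is shielded by the benzyl group of the (R)-auxiliary, so C2 (R) and C3 (S) should be set together as the syn pair.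

Step 3
Reactants: 5 (4R)-4-benzyl-3-[(2R,3S)-3-hydroxy-2,6-dimethylhept-6-enoyl]-1,3-oxazolidin-2-one
Product: 6 (2S,3S)-2,6-dimethylhept-6-ene-1,3-diol
Conditions: LiBH4, H2O (1 equiv), Et2O, 0 °C
Reagents that add atoms: none
Why: Reductive removal of the auxiliary by hydride reduction of the imide carbonyl gives the 1,3-diol without touching either stereocentre (the C2 descriptor changes only through CIP priorities).

Step 4
Reactants: 6 (2S,3S)-2,6-dimethylhept-6-ene-1,3-diol
Product: 7 (2S,3S)-1-{[tert-butyl(dimethyl)silyl]oxy}-2,6-dimethylhept-6-en-3-ol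
Conditions: TBSCl (1.05 equiv), imidazole, CH2Cl2, 0 °C
Reagents that add atoms: tert-butyl(chloro)dimethylsilane, CC(C)(C)[Si](C)(C)Cl
Why: Silyl ether formation is much faster at the primary hydroxyl than at the hindered secondary one, so one equivalent should protect C1 selectively.

Step 5
Reactants: 7 (2S,3S)-1-{[tert-butyl(dimethyl)silyl]oxy}-2,6-dimethylhept-6-en-3-ol
Product: 8 (2S,3S)-1-{[tert-butyl(dimethyl)silyl]oxy}-2,6-dimethylhept-6-en-3-yl methanesulfonate
Conditions: MsCl, Et3N, CH2Cl2, 0 °C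
Reagents that add atoms: methanesulfonyl chloride, CS(=O)(=O)Cl
Why: Mesylate formation with retention turns C3 into the electrophile for the later ring closure while C1 stays at the alcohol oxidation level, which rules out β-elimination towards a carbonyl.

Step 6
Reactants: 8 (2S,3S)-1-{[tert-butyl(dimethyl)silyl]oxy}-2,6-dimethylhept-6-en-3-yl methanesulfonate
Product: 9 (2S,3S)-1-{[tert-butyl(dimethyl)silyl]oxy}-6-hydroperoxy-6-methoxy-2-methylheptan-3-yl methanesulfonate (both C6 epimers)
Conditions: O3, CH2Cl2/MeOH (4:1), −78 °C; N2 purge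
Reagents that add atoms: ozone, [O-][O+]=O; methanol, CO
Why: Criegee ozonolysis of the 1,1-disubstituted alkene with methanol capture should place the α-methoxy hydroperoxide on the more substituted (ketone-derived) carbon, the future C6, while the mesylate and silyl ether are inert to ozone at −78 °C.

Step 7
Reactants: 9 (2S,3S)-1-{[tert-butyl(dimethyl)silyl]oxy}-6-hydroperoxy-6-methoxy-2-methylheptan-3-yl methanesulfonate
Product: 10 tert-butyl-{(2S)-2-[(3R)-6-methoxy-6-methyl-1,2-dioxan-3-yl]propoxy}dimethylsilane (both C6 epimers)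
Conditions: KOt-Bu, 18-crown-6, toluene, 0 °C → rt
Reagents that add atoms: none
Why: Intramolecular Williamson-type alkylation of the hydroperoxide anion, a 6-exo-tet displacement of the mesylate with inversion, should turn the (3S) carbinol carbon into the (3R) peroxide carbon and close the 1,2-dioxane; the C6 ketal mixture converges in step 8.

Step 8
Reactants: 10 tert-butyl-{(2S)-2-[(3R)-6-methoxy-6-methyl-1,2-dioxan-3-yl]propoxy}dimethylsilane
Product: 12 tert-butyl-{(2S)-2-[(3R,6S)-6-methyl-6-(prop-2-en-1-yl)-1,2-dioxan-3-yl]propoxy}dimethylsilane, via peroxycarbenium ion 11 (not isolated)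
Conditions: allylSiMe3, TMSOTf (0.3 equiv), CH2Cl2, −78 °C
Reagents that add atoms: allyltrimethylsilane, C=CC[Si](C)(C)C
Why: Hosomi–Sakurai-type allylation of a cyclic peroxyketal, in which TMSOTf ionises the exocyclic methoxy group and the allylsilane should add axially to the half-chair cation that has the C3 substituent pseudo-equatorial, placing the allyl group cis to the C3 side chain and the methyl equatorial as the target requires at C6.

Step 9
Reactants: 12 tert-butyl-{(2S)-2-[(3R,6S)-6-methyl-6-(prop-2-en-1-yl)-1,2-dioxan-3-yl]propoxy}dimethylsilane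
Product: 14 3-{(3R,6R)-3-[(2S)-1-{[tert-butyl(dimethyl)silyl]oxy}propan-2-yl]-6-methyl-1,2-dioxan-6-yl}propan-1-ol, via B-alkyl borane 13 (not isolated)
Conditions: 9-BBN, THF, 0 °C → rt; then NaBO3·4H2O, H2O, rt
Reagents that add atoms: sodium perborate, [Na+].[Na+].O[B-]1(O)OO[B-](O)(O)OO1
Why: Anti-Markovnikov hydroboration of the terminal alkene followed by mild perborate oxidation of the C–B bond gives the primary alcohol under conditions the dialkyl peroxide and silyl ether should survive (hydroboration–oxidation).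

Step 10
Reactants: 14 3-{(3R,6R)-3-[(2S)-1-{[tert-butyl(dimethyl)silyl]oxy}propan-2-yl]-6-methyl-1,2-dioxan-6-yl}propan-1-ol
Product: 15 3-{(3R,6S)-3-[(2S)-1-{[tert-butyl(dimethyl)silyl]oxy}propan-2-yl]-6-methyl-1,2-dioxan-6-yl}propanal
Conditions: TEMPO (10 mol %), PhI(OAc)2, CH2Cl2, rt
Reagents that add atoms: none
Why: Oxoammonium (TEMPO) oxidation gives the aldehyde under near-neutral conditions that do not endanger the O–O bond.

Step 11
Reactants: 15 3-{(3R,6S)-3-[(2S)-1-{[tert-butyl(dimethyl)silyl]oxy}propan-2-yl]-6-methyl-1,2-dioxan-6-yl}propanal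
Product: 16 tert-butyl-{(2S)-2-[(3R,6R)-6-(4,4-dibromobut-3-en-1-yl)-6-methyl-1,2-dioxan-3-yl]propoxy}dimethylsilane
Conditions: CBr4, PPh3, 2,6-lutidine, CH2Cl2, 0 °C
Reagents that add atoms: tetrabromomethane, BrC(Br)(Br)Br
Why: Ramirez dibromo-olefination (first stage of the Corey–Fuchs sequence) converts the aldehyde into the gem-dibromoalkene whose CBr2 carbon is the future methyl-bearing olefinic carbon.

Step 12
Reactants: 17 β-cyclocitral (2,6,6-trimethylcyclohex-1-ene-1-carbaldehyde)
Product: 18 β-cyclogeraniol [(2,6,6-trimethylcyclohex-1-en-1-yl)methanol]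
Conditions: NaBH4, MeOH, 0 °C
Reagents that add atoms: none
Why: Borohydride 1,2-reduction of the hindered enal gives the allylic alcohol needed for directed epoxidation.

Step 13
Reactants: 18 β-cyclogeraniol
Product: 19 [(1R,6R)-2,2,6-trimethyl-7-oxabicyclo[4.1.0]heptan-1-yl]methanol
Conditions: Ti(Oi-Pr)4 (20 mol %), D-(−)-diethyl tartrate (24 mol %), t-BuOOH, 4 Å MS, CH2Cl2, −20 °C
Reagents that add atoms: tert-butyl hydroperoxide, CC(C)(C)OO
Why: Sharpless asymmetric epoxidation, in which the allylic hydroxyl binds the titanium tartrate catalyst and D-(−)-diethyl tartrate should deliver oxygen to the face of the tetrasubstituted alkene that gives the (1R,6R)-epoxy alcohol, setting both epoxide stereocentres.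

Step 14
Reactants: 19 [(1R,6R)-2,2,6-trimethyl-7-oxabicyclo[4.1.0]heptan-1-yl]methanol
Product: 20 (1S,6R)-2,2,6-trimethyl-7-oxabicyclo[4.1.0]heptane-1-carbaldehyde
Conditions: Dess–Martin periodinane, pyridine, CH2Cl2, 0 °C → rt
Reagents that add atoms: none
Why: Buffered Dess–Martin oxidation gives the epoxy aldehyde, which has no α-hydrogen and cannot epimerise.

Step 15
Reactants: 20 (1S,6R)-2,2,6-trimethyl-7-oxabicyclo[4.1.0]heptane-1-carbaldehyde
Product: 21 methyl (2E)-3-[(1S,6R)-2,2,6-trimethyl-7-oxabicyclo[4.1.0]heptan-1-yl]prop-2-enoate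
Conditions: Ph3P=CHCO2Me, toluene, 80 °C
Reagents that add atoms: methyl (triphenyl-λ5-phosphanylidene)acetate, COC(=O)C=P(c1ccccc1)(c1ccccc1)c1ccccc1
Why: Wittig reaction with a stabilised ylide should give the E-enoate, and the fully substituted epoxide is inert to the ylide.

Step 16
Reactants: 21 methyl (2E)-3-[(1S,6R)-2,2,6-trimethyl-7-oxabicyclo[4.1.0]heptan-1-yl]prop-2-enoate
Product: 22 methyl 3-[(1S,6R)-2,2,6-trimethyl-7-oxabicyclo[4.1.0]heptan-1-yl]propanoate
Conditions: 2-nitrobenzenesulfonohydrazide, Et3N, CH2Cl2, rt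
Reagents that add atoms: none
Why: Diimide reduction transfers H2 to the disubstituted C=C in a concerted syn fashion and, unlike catalytic hydrogenation or hydride conjugate reduction, should not open the adjacent allylic epoxide.

Step 17
Reactants: 22 methyl 3-[(1S,6R)-2,2,6-trimethyl-7-oxabicyclo[4.1.0]heptan-1-yl]propanoate
Product: 23 3-[(1S,6R)-2,2,6-trimethyl-7-oxabicyclo[4.1.0]heptan-1-yl]propanoic acid
Conditions: LiOH·H2O, THF/MeOH/H2O, rt; then 0.5 M HCl to pH 5, 0 °C
Reagents that add atoms: lithium hydroxide, [Li+].[OH-]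
Why: Ester saponification is harmless to the epoxide, and acidification only to pH 5 in the cold should keep the acid-labile tetrasubstituted oxirane intact.

Step 18
Reactants: 23 3-[(1S,6R)-2,2,6-trimethyl-7-oxabicyclo[4.1.0]heptan-1-yl]propanoic acid
Product: 25 (1S,6R)-1-(2-iodoethyl)-2,2,6-trimethyl-7-oxabicyclo[4.1.0]heptane, via Barton ester 24 (not isolated)
Conditions: 1-hydroxypyridine-2(1H)-thione, DCC, DMAP (cat.), CH2Cl2, rt, dark; then CHI3, hν (visible), rt
Reagents that add atoms: iodoform, IC(I)I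
Why: Barton decarboxylative iodination, in which the thiohydroxamate ester fragments under light to a primary alkyl radical that is separated from the oxirane by one CH2 (so it cannot open the ring) and abstracts iodine from CHI3.

Step 19
Reactants: 25 (1S,6R)-1-(2-iodoethyl)-2,2,6-trimethyl-7-oxabicyclo[4.1.0]heptane; 16 tert-butyl-{(2S)-2-[(3R,6R)-6-(4,4-dibromobut-3-en-1-yl)-6-methyl-1,2-dioxan-3-yl]propoxy}dimethylsilane
Product: 29 tert-butyl-{(2S)-2-[(3R,6R)-6-methyl-6-{(3E)-4-methyl-6-[(1S,6R)-2,2,6-trimethyl-7-oxabicyclo[4.1.0]heptan-1-yl]hex-3-en-1-yl}-1,2-dioxan-3-yl]propoxy}dimethylsilane, via alkyllithium 26 (not isolated), via alkylzinc bromide 27 (not isolated), via Z-bromoalkene 28 (not isolated)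
Conditions: 25 (1.3 equiv), t-BuLi (2.7 equiv), Et2O, −78 °C; ZnBr2, THF, −78 → 0 °C; 16, PdCl2(DPEphos) (5 mol %), THF, 0 → 23 °C; then Me2Zn, Pd[P(t-Bu)3]2 (5 mol %), 23 °C
Reagents that add atoms: dimethylzinc, C[Zn]C
Why: Iodine–lithium exchange and transmetalation give the alkylzinc; zerovalent palladium (formed from the divalent precatalyst) inserts only into the C–Br bond trans to the dioxane-bearing chain, the less hindered one, and transmetalation and reductive elimination form the C(sp2)–C(sp3) bond to give the Z-bromoalkene. The remaining, more hindered C–Br bond is then taken up by the more active tri-tert-butylphosphine catalyst and methylated by Me2Zn with retention, so the methyl ends up cis to the dioxane chain and the E-trisubstituted olefin results. The closest known reaction type is the trans-selective Negishi monoalkylation of 1,1-dibromo-1-alkenes with alkylzinc reagents followed by a stereoretentive second coupling in the same flask. No ring is closed and no stereocentre is created; the new stereo element is the olefin geometry, controlled by the site selectivity of the first oxidative addition and by retention in the second coupling. The step needs chemoselectivity for C–Br over the O–O bond and the oxirane, which should be secured by the mild organozinc at room temperature, the unstrained dialkyl peroxide, the fully substituted and shielded epoxide carbons, and a donor solvent that damps the Lewis acidity of the zinc salts.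

Step 20
Reactants: 29 tert-butyl-{(2S)-2-[(3R,6R)-6-methyl-6-{(3E)-4-methyl-6-[(1S,6R)-2,2,6-trimethyl-7-oxabicyclo[4.1.0]heptan-1-yl]hex-3-en-1-yl}-1,2-dioxan-3-yl]propoxy}dimethylsilane
Product: 30 (2S)-2-[(3R,6R)-6-methyl-6-{(3E)-4-methyl-6-[(1S,6R)-2,2,6-trimethyl-7-oxabicyclo[4.1.0]heptan-1-yl]hex-3-en-1-yl}-1,2-dioxan-3-yl]propan-1-ol
Conditions: TBAF, AcOH, THF, 0 °C → rt
Reagents that add atoms: none
Why: Fluoride-mediated desilylation of the primary silyl ether, buffered with AcOH so that the medium stays non-basic towards the C3–H of the dioxane.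

Step 21
Reactants: 30 (2S)-2-[(3R,6R)-6-methyl-6-{(3E)-4-methyl-6-[(1S,6R)-2,2,6-trimethyl-7-oxabicyclo[4.1.0]heptan-1-yl]hex-3-en-1-yl}-1,2-dioxan-3-yl]propan-1-ol
Product: 32 (2R)-2-[(3R,6R)-6-methyl-6-{(3E)-4-methyl-6-[(1S,6R)-2,2,6-trimethyl-7-oxabicyclo[4.1.0]heptan-1-yl]hex-3-en-1-yl}-1,2-dioxan-3-yl]propanoic acid, via aldehyde 31 (not isolated)
Conditions: TEMPO (20 mol %), PhI(OAc)2 (2.5 equiv), MeCN/pH 7 phosphate buffer (1:1), rt
Reagents that add atoms: water, O
Why: Oxoammonium (TEMPO) oxidation in buffered aqueous acetonitrile takes the primary alcohol through the aldehyde and its hydrate to the acid at neutral pH, which should spare the trisubstituted alkene, the epoxide, the O–O bond and the α-stereocentre.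

**Compound list**
1 | 4-methylpent-4-en-1-ol | C=C(C)CCCO | starting material
2 | 4-methylpent-4-enal | C=C(C)CCC=O | intermediate
3 | (4R)-4-benzyl-3-propanoyl-1,3-oxazolidin-2-one | CCC(=O)N1[C@H](Cc2ccccc2)COC1=O | starting material
4 | (4R)-4-benzyl-3-[(1Z)-1-(dibutylboranyloxy)prop-1-en-1-yl]-1,3-oxazolidin-2-one (Z-boron enolate) | C/C=C(\OB(CCCC)CCCC)N1[C@H](Cc2ccccc2)COC1=O | intermediate (not isolated)
5 | (4R)-4-benzyl-3-[(2R,3S)-3-hydroxy-2,6-dimethylhept-6-enoyl]-1,3-oxazolidin-2-one | C=C(C)CC[C@H](O)[C@@H](C)C(=O)N1[C@H](Cc2ccccc2)COC1=O | intermediate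
6 | (2S,3S)-2,6-dimethylhept-6-ene-1,3-diol | C=C(C)CC[C@H](O)[C@@H](C)CO | intermediate
7 | (2S,3S)-1-{[tert-butyl(dimethyl)silyl]oxy}-2,6-dimethylhept-6-en-3-ol | C=C(C)CC[C@H](O)[C@@H](C)CO[Si](C)(C)C(C)(C)C | intermediate
8 | (2S,3S)-1-{[tert-butyl(dimethyl)silyl]oxy}-2,6-dimethylhept-6-en-3-yl methanesulfonate | C=C(C)CC[C@H](OS(C)(=O)=O)[C@@H](C)CO[Si](C)(C)C(C)(C)C | intermediate
9 | (2S,3S)-1-{[tert-butyl(dimethyl)silyl]oxy}-6-hydroperoxy-6-methoxy-2-methylheptan-3-yl methanesulfonate (both C6 epimers) | COC(C)(OO)CC[C@H](OS(C)(=O)=O)[C@@H](C)CO[Si](C)(C)C(C)(C)C | intermediate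
10 | tert-butyl-{(2S)-2-[(3R)-6-methoxy-6-methyl-1,2-dioxan-3-yl]propoxy}dimethylsilane (both C6 epimers) | COC1(C)CC[C@H]([C@@H](C)CO[Si](C)(C)C(C)(C)C)OO1 | intermediate
11 | (3R)-3-[(2S)-1-{[tert-butyl(dimethyl)silyl]oxy}propan-2-yl]-6-methyl-4,5-dihydro-3H-1,2-dioxin-1-ium (peroxycarbenium ion) | CC1=[O+]O[C@H](CC1)[C@@H](C)CO[Si](C)(C)C(C)(C)C | intermediate (not isolated)
12 | tert-butyl-{(2S)-2-[(3R,6S)-6-methyl-6-(prop-2-en-1-yl)-1,2-dioxan-3-yl]propoxy}dimethylsilane | C=CC[C@]1(C)CC[C@H]([C@@H](C)CO[Si](C)(C)C(C)(C)C)OO1 | intermediate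
13 | 9-(3-{(3R,6R)-3-[(2S)-1-{[tert-butyl(dimethyl)silyl]oxy}propan-2-yl]-6-methyl-1,2-dioxan-6-yl}propyl)-9-borabicyclo[3.3.1]nonane | B1(CCC[C@]3(C)CC[C@H]([C@@H](C)CO[Si](C)(C)C(C)(C)C)OO3)C2CCCC1CCC2 | intermediate (not isolated)
14 | 3-{(3R,6R)-3-[(2S)-1-{[tert-butyl(dimethyl)silyl]oxy}propan-2-yl]-6-methyl-1,2-dioxan-6-yl}propan-1-ol | OCCC[C@]1(C)CC[C@H]([C@@H](C)CO[Si](C)(C)C(C)(C)C)OO1 | intermediate
15 | 3-{(3R,6S)-3-[(2S)-1-{[tert-butyl(dimethyl)silyl]oxy}propan-2-yl]-6-methyl-1,2-dioxan-6-yl}propanal | O=CCC[C@]1(C)CC[C@H]([C@@H](C)CO[Si](C)(C)C(C)(C)C)OO1 | intermediate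
16 | tert-butyl-{(2S)-2-[(3R,6R)-6-(4,4-dibromobut-3-en-1-yl)-6-methyl-1,2-dioxan-3-yl]propoxy}dimethylsilane | BrC(Br)=CCC[C@]1(C)CC[C@H]([C@@H](C)CO[Si](C)(C)C(C)(C)C)OO1 | intermediate
17 | β-cyclocitral (2,6,6-trimethylcyclohex-1-ene-1-carbaldehyde) | CC1=C(C=O)C(C)(C)CCC1 | starting material
18 | β-cyclogeraniol [(2,6,6-trimethylcyclohex-1-en-1-yl)methanol] | CC1=C(CO)C(C)(C)CCC1 | intermediate
19 | [(1R,6R)-2,2,6-trimethyl-7-oxabicyclo[4.1.0]heptan-1-yl]methanol | OC[C@@]12O[C@]1(C)CCCC2(C)C | intermediate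
20 | (1S,6R)-2,2,6-trimethyl-7-oxabicyclo[4.1.0]heptane-1-carbaldehyde | O=C[C@@]12O[C@]1(C)CCCC2(C)C | intermediate
21 | methyl (2E)-3-[(1S,6R)-2,2,6-trimethyl-7-oxabicyclo[4.1.0]heptan-1-yl]prop-2-enoate | COC(=O)/C=C/[C@@]12O[C@]1(C)CCCC2(C)C | intermediate
22 | methyl 3-[(1S,6R)-2,2,6-trimethyl-7-oxabicyclo[4.1.0]heptan-1-yl]propanoate | COC(=O)CC[C@@]12O[C@]1(C)CCCC2(C)C | intermediate
23 | 3-[(1S,6R)-2,2,6-trimethyl-7-oxabicyclo[4.1.0]heptan-1-yl]propanoic acid | OC(=O)CC[C@@]12O[C@]1(C)CCCC2(C)C | intermediate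
24 | 2-thioxopyridin-1(2H)-yl 3-[(1S,6R)-2,2,6-trimethyl-7-oxabicyclo[4.1.0]heptan-1-yl]propanoate (Barton ester) | S=C1C=CC=CN1OC(=O)CC[C@@]12O[C@]1(C)CCCC2(C)C | intermediate (not isolated)
25 | (1S,6R)-1-(2-iodoethyl)-2,2,6-trimethyl-7-oxabicyclo[4.1.0]heptane | ICC[C@@]12O[C@]1(C)CCCC2(C)C | intermediate
26 | {2-[(1S,6R)-2,2,6-trimethyl-7-oxabicyclo[4.1.0]heptan-1-yl]ethyl}lithium | [Li]CC[C@@]12O[C@]1(C)CCCC2(C)C | intermediate (not isolated)
27 | bromo{2-[(1S,6R)-2,2,6-trimethyl-7-oxabicyclo[4.1.0]heptan-1-yl]ethyl}zinc | Br[Zn]CC[C@@]12O[C@]1(C)CCCC2(C)C | intermediate (not isolated)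
28 | tert-butyl-{(2S)-2-[(3R,6R)-6-{(3Z)-4-bromo-6-[(1S,6R)-2,2,6-trimethyl-7-oxabicyclo[4.1.0]heptan-1-yl]hex-3-en-1-yl}-6-methyl-1,2-dioxan-3-yl]propoxy}dimethylsilane | Br/C(=C\CC[C@]1(C)CC[C@H]([C@@H](C)CO[Si](C)(C)C(C)(C)C)OO1)CC[C@@]12O[C@]1(C)CCCC2(C)C | intermediate (not isolated)
29 | tert-butyl-{(2S)-2-[(3R,6R)-6-methyl-6-{(3E)-4-methyl-6-[(1S,6R)-2,2,6-trimethyl-7-oxabicyclo[4.1.0]heptan-1-yl]hex-3-en-1-yl}-1,2-dioxan-3-yl]propoxy}dimethylsilane | C/C(=C\CC[C@]1(C)CC[C@H]([C@@H](C)CO[Si](C)(C)C(C)(C)C)OO1)CC[C@@]12O[C@]1(C)CCCC2(C)C | intermediate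
30 | (2S)-2-[(3R,6R)-6-methyl-6-{(3E)-4-methyl-6-[(1S,6R)-2,2,6-trimethyl-7-oxabicyclo[4.1.0]heptan-1-yl]hex-3-en-1-yl}-1,2-dioxan-3-yl]propan-1-ol | C/C(=C\CC[C@]1(C)CC[C@H]([C@@H](C)CO)OO1)CC[C@@]12O[C@]1(C)CCCC2(C)C | intermediate
31 | (2R)-2-[(3R,6R)-6-methyl-6-{(3E)-4-methyl-6-[(1S,6R)-2,2,6-trimethyl-7-oxabicyclo[4.1.0]heptan-1-yl]hex-3-en-1-yl}-1,2-dioxan-3-yl]propanal | C/C(=C\CC[C@]1(C)CC[C@H]([C@@H](C)C=O)OO1)CC[C@@]12O[C@]1(C)CCCC2(C)C | intermediate (not isolated)
32 | (2R)-2-[(3R,6R)-6-methyl-6-{(3E)-4-methyl-6-[(1S,6R)-2,2,6-trimethyl-7-oxabicyclo[4.1.0]heptan-1-yl]hex-3-en-1-yl}-1,2-dioxan-3-yl]propanoic acid | C/C(=C\CC[C@]1(C)CC[C@H]([C@@H](C)C(=O)O)OO1)CC[C@@]12O[C@]1(C)CCCC2(C)C | target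

**Totals**
Total step count: 21. Longest linear sequence: 14 steps (steps 1–11, then 19–21); the epoxide arm (steps 12–18) has 7 steps.

**Steps most likely to fail**

Step 19. Processes at risk: Lewis-acid-driven opening or rearrangement of the tetrasubstituted epoxide while the zinc reagent is made and used, insertion of low-valent palladium into the O–O bond, and loss of olefin geometry in the second coupling. The fallback sets out from 25 and 16 and returns at 29. Compound 25 is exchanged with t-BuLi (Et2O, −78 °C) and trapped with 9-methoxy-9-borabicyclo[3.3.1]nonane to give lithium borinate F1, a non-Lewis-acidic alkyl donor. B-alkyl Suzuki–Miyaura coupling of F1 with 16 (PdCl2(dppf), AsPh3, Cs2CO3, DMF/THF/H2O, rt) should again engage only the bromide trans to the chain and give Z-bromoalkene 28, which is now isolated and checked for geometry. Stille methylation of 28 (Me4Sn, Pd[P(t-Bu)3]2, CsF, 1,4-dioxane, 40 °C) then gives 29.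

Step 8. Processes at risk: slow capture of the peroxycarbenium ion by the weakly nucleophilic allylsilane, which lets Lewis-acid heterolysis of the O–O bond and attack on the wrong face of C6 compete. The fallback sets out from 10 and returns at 12. Mukaiyama-type addition of the much more nucleophilic silyl ketene thioacetal [1-(ethylsulfanyl)ethenyl]oxy(trimethyl)silane (TMSOTf or TiCl4, CH2Cl2, −78 °C) should give thioester F2 with the same axial sense. DIBAL-H (CH2Cl2, −78 °C) reduces it to aldehyde F3, and Wittig methylenation (Ph3P=CH2, THF, −78 → 0 °C) converts this into 12.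

Step 7. Process at risk: E2 elimination of the hindered secondary mesylate outrunning the 6-exo displacement by the tertiary peroxide anion. The fallback sets out from 6 and returns at 10. Monotosylation of the primary hydroxyl (TsCl, pyridine, 0 °C) gives tosylate F4, and KOt-Bu (THF, 0 °C → rt) closes oxetane F5 with retention at the carbinol carbon. Ozonolysis in CH2Cl2/MeOH (−78 °C) gives hydroperoxy ketal F6. A Lewis acid (TMSOTf, CH2Cl2, −78 °C) should then promote 6-exo opening of the oxetane at its secondary carbon by the hydroperoxide with inversion, giving dioxane alcohol F7. Silylation (TBSCl, imidazole, CH2Cl2) converts it into 10.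

**Further compounds**
F1 | step 19 | lithium 9-methoxy-9-{2-[(1S,6R)-2,2,6-trimethyl-7-oxabicyclo[4.1.0]heptan-1-yl]ethyl}-9-boranuidabicyclo[3.3.1]nonane | [Li+].CO[B-]1(CC[C@@]23O[C@]2(C)CCCC3(C)C)C4CCCC1CCC4
F2 | step 8 | S-ethyl {(3R,6S)-3-[(2S)-1-{[tert-butyl(dimethyl)silyl]oxy}propan-2-yl]-6-methyl-1,2-dioxan-6-yl}ethanethioate | CCSC(=O)C[C@]1(C)CC[C@H]([C@@H](C)CO[Si](C)(C)C(C)(C)C)OO1
F3 | step 8 | {(3R,6S)-3-[(2S)-1-{[tert-butyl(dimethyl)silyl]oxy}propan-2-yl]-6-methyl-1,2-dioxan-6-yl}acetaldehyde | O=CC[C@]1(C)CC[C@H]([C@@H](C)CO[Si](C)(C)C(C)(C)C)OO1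
F4 | step 7 | (2S,3S)-3-hydroxy-2,6-dimethylhept-6-en-1-yl 4-methylbenzenesulfonate | C=C(C)CC[C@H](O)[C@@H](C)COS(=O)(=O)c1ccc(C)cc1
F5 | step 7 | (2S,3S)-3-methyl-2-(3-methylbut-3-en-1-yl)oxetane | C=C(C)CC[C@@H]1OC[C@@H]1C
F6 | step 7 | (2S,3S)-2-(3-hydroperoxy-3-methoxybutyl)-3-methyloxetane (both epimers at the ketal carbon) | COC(C)(OO)CC[C@@H]1OC[C@@H]1C
F7 | step 7 | (2S)-2-[(3R)-6-methoxy-6-methyl-1,2-dioxan-3-yl]propan-1-ol (both C6 epimers) | COC1(C)CC[C@H]([C@@H](C)CO)OO1
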